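**Assumption:** the target has no stereocentre and no stereogenic double bond, so no enantiocontrol is needed; the stereocentres of intermediates 7–9 are racemic and are erased on aromatisation.

## Retrosynthetic overview

1. Target 20 comes from 18 by hydroxide cleavage of the aryl tosylate and the methyl ester; both prenyl groups come from cross-metathesis of the 3,5-diallyl phenol 15 with 2-methyl-2-butene.
2. 15 comes from resorcylate 10 by two O-allylation/aromatic Claisen cycles at the 4-OH (first to C3, then 2-O-methylation, then to C5).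
3. 10 comes from cyclohexane-1,3-dione 8 by bromination–dehydrobromination.
4. 8 comes from the key C–C bond formation: intermolecular Michael addition of dimethyl malonate 6 to enone 5, closed in the same flask by an intramolecular Claisen (Dieckmann) condensation.
5. 5 comes from methyl 3-(4-hydroxyphenyl)propanoate 1 by tosylation, DIBAL-H and Wittig; only the benzoate ring is built (step 4, aromatised in step 5), the phenol ring is bought.

## Route

**Step 1**
Reactants: 1 methyl 3-(4-hydroxyphenyl)propanoate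
Product: 2 methyl 3-[4-(tosyloxy)phenyl]propanoate
Conditions: TsCl (1.1 eq), K2CO3 (1.5 eq), acetone, reflux
Reagents that add atoms: p-toluenesulfonyl chloride, Cc1ccc(cc1)S(=O)(=O)Cl
Why: O-sulfonylation of the phenoxide gives an aryl tosylate that survives acid, bromine, 190 °C and the Ru carbene, and is removed by hydroxide in the last step.

**Step 2**
Reactants: 2 methyl 3-[4-(tosyloxy)phenyl]propanoate
Product: 3 3-[4-(tosyloxy)phenyl]propanal
Conditions: DIBAL-H (1.1 eq), CH2Cl2, −78 °C; Rochelle salt work-up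
Reagents that add atoms: none
Why: Partial ester reduction with DIBAL-H stops at the aluminium hemiacetal at −78 °C and gives the aldehyde on work-up, while the aryl sulfonate is not reduced at this temperature.

**Step 3**
Reactants: 3 3-[4-(tosyloxy)phenyl]propanal; 4 1-(triphenyl-λ5-phosphanylidene)propan-2-one
Product: 5 (E)-6-[4-(tosyloxy)phenyl]hex-3-en-2-one
Conditions: CH2Cl2, rt to 40 °C
Reagents that add atoms: none
Why: Wittig olefination with a stabilised ylide gives the E-enone cleanly under neutral conditions.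

**Step 4**
Reactants: 5 (E)-6-[4-(tosyloxy)phenyl]hex-3-en-2-one; 6 dimethyl malonate
Product: 8 methyl 2,4-dioxo-6-{2-[4-(tosyloxy)phenyl]ethyl}cyclohexane-1-carboxylate, via malonate Michael adduct 7 (not isolated)
Conditions: 6 (1.2 eq), NaH (1.1 eq), THF, 0 °C; add 5; reflux; then 1 M HCl
Reagents that add atoms: none
Why: Intermolecular Michael addition of sodiomalonate to the enone is followed by intramolecular Claisen (Dieckmann) condensation of the methyl ketone enolate onto a malonate ester, driven by the stabilised dione enolate; the alkoxide-free aprotic base spares the aryl sulfonate, and the racemic stereocentres are erased in step 5.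

**Step 5**
Reactants: 8 methyl 2,4-dioxo-6-{2-[4-(tosyloxy)phenyl]ethyl}cyclohexane-1-carboxylate
Product: 10 methyl 2,4-dihydroxy-6-{2-[4-(tosyloxy)phenyl]ethyl}benzoate, via 3-bromo-1,3-dione 9 (not isolated)
Conditions: Br2 (1.0 eq), DMF, 0 °C; then 80 °C
Reagents that add atoms: none
Why: Bromination of the dione enol followed by thermal dehydrobromination aromatises the ring to the resorcylate, and the deactivated tosyloxyphenyl ring is not brominated.

**Step 6**
Reactants: 10 methyl 2,4-dihydroxy-6-{2-[4-(tosyloxy)phenyl]ethyl}benzoate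
Product: 11 methyl 4-(allyloxy)-2-hydroxy-6-{2-[4-(tosyloxy)phenyl]ethyl}benzoate
Conditions: allyl bromide (1.05 eq), K2CO3 (1.2 eq), acetone, reflux
Reagents that add atoms: allyl bromide, C=CCBr
Why: Williamson etherification is selective for the more acidic 4-OH because the 2-OH is hydrogen-bonded to the ester carbonyl.

**Step 7**
Reactants: 11 methyl 4-(allyloxy)-2-hydroxy-6-{2-[4-(tosyloxy)phenyl]ethyl}benzoate
Product: 12 methyl 3-allyl-2,4-dihydroxy-6-{2-[4-(tosyloxy)phenyl]ethyl}benzoate
Conditions: 1,2-dichlorobenzene, 190 °C, sealed tube, Ar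
Reagents that add atoms: none
Why: Aromatic Claisen rearrangement goes to C3 because the 2-OH/ester chelate fixes the C3=C4 bond and C5 is more hindered, and any 5-allyl isomer would converge on 15 after steps 8–10.

**Step 8**
Reactants: 12 methyl 3-allyl-2,4-dihydroxy-6-{2-[4-(tosyloxy)phenyl]ethyl}benzoate
Product: 13 methyl 3-allyl-4-(allyloxy)-2-hydroxy-6-{2-[4-(tosyloxy)phenyl]ethyl}benzoate
Conditions: allyl bromide (1.1 eq), K2CO3 (1.3 eq), acetone, reflux
Reagents that add atoms: allyl bromide, C=CCBr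
Why: Williamson etherification again takes the free 4-OH in preference to the chelated, doubly flanked 2-OH.

**Step 9**
Reactants: 13 methyl 3-allyl-4-(allyloxy)-2-hydroxy-6-{2-[4-(tosyloxy)phenyl]ethyl}benzoate
Product: 14 methyl 3-allyl-4-(allyloxy)-2-methoxy-6-{2-[4-(tosyloxy)phenyl]ethyl}benzoate
Conditions: MeI (3 eq), K2CO3 (3 eq), DMF, 50 °C
Reagents that add atoms: iodomethane, CI
Why: With the 4-oxygen capped, forcing Williamson O-methylation in a dipolar aprotic solvent alkylates the only remaining phenol, the chelated 2-OH.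

**Step 10**
Reactants: 14 methyl 3-allyl-4-(allyloxy)-2-methoxy-6-{2-[4-(tosyloxy)phenyl]ethyl}benzoate
Product: 15 methyl 3,5-diallyl-4-hydroxy-2-methoxy-6-{2-[4-(tosyloxy)phenyl]ethyl}benzoate
Conditions: 1,2-dichlorobenzene, 190 °C, sealed tube, Ar
Reagents that add atoms: none
Why: In this second aromatic Claisen rearrangement C3 is blocked, so the [3,3] shift can only deliver the allyl group to C5 and frees the 4-OH.

**Step 11**
Reactants: 15 methyl 3,5-diallyl-4-hydroxy-2-methoxy-6-{2-[4-(tosyloxy)phenyl]ethyl}benzoate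
Product: 18 methyl 4-hydroxy-2-methoxy-3,5-bis(3-methylbut-2-en-1-yl)-6-{2-[4-(tosyloxy)phenyl]ethyl}benzoate, via 3-prenyl-5-allyl ester 16 (not isolated), via 3-allyl-5-prenyl ester 17 (not isolated)
Conditions: Grubbs II (2 × 5 mol%), 2-methyl-2-butene/CH2Cl2 (1:1), 40 °C, sealed tube
Reagents that add atoms: 2-methyl-2-butene, CC=C(C)C
Why: Olefin cross-metathesis with a large excess of 2-methyl-2-butene turns each terminal allyl group into a prenyl group with loss of propene; the two allyl groups react independently, so 16 and 17 are parallel mono-metathesis intermediates, and the phenol, ester and sulfonate are inert.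

**Step 12**
Reactants: 18 methyl 4-hydroxy-2-methoxy-3,5-bis(3-methylbut-2-en-1-yl)-6-{2-[4-(tosyloxy)phenyl]ethyl}benzoate
Product: 20 4-hydroxy-6-[2-(4-hydroxyphenyl)ethyl]-2-methoxy-3,5-bis(3-methylbut-2-en-1-yl)benzoic acid, via detosylated methyl ester 19 (not isolated)
Conditions: KOH (15 eq), DMSO/H2O (3:1), 80 °C, Ar; then 1 M HCl, 0 °C, to pH 3
Reagents that add atoms: potassium hydroxide, [K+].[OH-]
Why: Hydroxide first cleaves the aryl sulfonate at sulfur and then saponifies the di-ortho-substituted ester (BAc2), the alcohol-free medium avoids alkyl tosylate formation, and basic conditions with cold mild acidification avoid chroman formation and decarboxylation.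

## Compound list

1 | methyl 3-(4-hydroxyphenyl)propanoate | COC(=O)CCc1ccc(O)cc1 | starting material
2 | methyl 3-[4-(tosyloxy)phenyl]propanoate | COC(=O)CCc1ccc(OS(=O)(=O)c2ccc(C)cc2)cc1 | intermediate
3 | 3-[4-(tosyloxy)phenyl]propanal | O=CCCc1ccc(OS(=O)(=O)c2ccc(C)cc2)cc1 | intermediate
4 | 1-(triphenyl-λ5-phosphanylidene)propan-2-one | CC(=O)C=P(c1ccccc1)(c1ccccc1)c1ccccc1 | starting material
5 | (E)-6-[4-(tosyloxy)phenyl]hex-3-en-2-one | CC(=O)/C=C/CCc1ccc(OS(=O)(=O)c2ccc(C)cc2)cc1 | intermediate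
6 | dimethyl malonate | COC(=O)CC(=O)OC | starting material
7 | dimethyl 2-{5-oxo-1-[4-(tosyloxy)phenyl]hexan-3-yl}malonate (racemic; not isolated) | COC(=O)C(C(=O)OC)C(CCc1ccc(OS(=O)(=O)c2ccc(C)cc2)cc1)CC(C)=O | intermediate
8 | methyl 2,4-dioxo-6-{2-[4-(tosyloxy)phenyl]ethyl}cyclohexane-1-carboxylate (racemic, enolised) | COC(=O)C1C(=O)CC(=O)CC1CCc1ccc(OS(=O)(=O)c2ccc(C)cc2)cc1 | intermediate
9 | methyl 3-bromo-2,4-dioxo-6-{2-[4-(tosyloxy)phenyl]ethyl}cyclohexane-1-carboxylate (racemic; not isolated) | COC(=O)C1C(=O)C(Br)C(=O)CC1CCc1ccc(OS(=O)(=O)c2ccc(C)cc2)cc1 | intermediate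
10 | methyl 2,4-dihydroxy-6-{2-[4-(tosyloxy)phenyl]ethyl}benzoate | COC(=O)c1c(O)cc(O)cc1CCc1ccc(OS(=O)(=O)c2ccc(C)cc2)cc1 | intermediate
11 | methyl 4-(allyloxy)-2-hydroxy-6-{2-[4-(tosyloxy)phenyl]ethyl}benzoate | COC(=O)c1c(O)cc(OCC=C)cc1CCc1ccc(OS(=O)(=O)c2ccc(C)cc2)cc1 | intermediate
12 | methyl 3-allyl-2,4-dihydroxy-6-{2-[4-(tosyloxy)phenyl]ethyl}benzoate | COC(=O)c1c(O)c(CC=C)c(O)cc1CCc1ccc(OS(=O)(=O)c2ccc(C)cc2)cc1 | intermediate
13 | methyl 3-allyl-4-(allyloxy)-2-hydroxy-6-{2-[4-(tosyloxy)phenyl]ethyl}benzoate | COC(=O)c1c(O)c(CC=C)c(OCC=C)cc1CCc1ccc(OS(=O)(=O)c2ccc(C)cc2)cc1 | intermediate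
14 | methyl 3-allyl-4-(allyloxy)-2-methoxy-6-{2-[4-(tosyloxy)phenyl]ethyl}benzoate | COC(=O)c1c(OC)c(CC=C)c(OCC=C)cc1CCc1ccc(OS(=O)(=O)c2ccc(C)cc2)cc1 | intermediate
15 | methyl 3,5-diallyl-4-hydroxy-2-methoxy-6-{2-[4-(tosyloxy)phenyl]ethyl}benzoate | COC(=O)c1c(OC)c(CC=C)c(O)c(CC=C)c1CCc1ccc(OS(=O)(=O)c2ccc(C)cc2)cc1 | intermediate
16 | methyl 5-allyl-4-hydroxy-2-methoxy-3-(3-methylbut-2-en-1-yl)-6-{2-[4-(tosyloxy)phenyl]ethyl}benzoate (not isolated; formed in parallel with 17) | COC(=O)c1c(OC)c(CC=C(C)C)c(O)c(CC=C)c1CCc1ccc(OS(=O)(=O)c2ccc(C)cc2)cc1 | intermediate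
17 | methyl 3-allyl-4-hydroxy-2-methoxy-5-(3-methylbut-2-en-1-yl)-6-{2-[4-(tosyloxy)phenyl]ethyl}benzoate (not isolated; formed in parallel with 16) | COC(=O)c1c(OC)c(CC=C)c(O)c(CC=C(C)C)c1CCc1ccc(OS(=O)(=O)c2ccc(C)cc2)cc1 | intermediate
18 | methyl 4-hydroxy-2-methoxy-3,5-bis(3-methylbut-2-en-1-yl)-6-{2-[4-(tosyloxy)phenyl]ethyl}benzoate | COC(=O)c1c(OC)c(CC=C(C)C)c(O)c(CC=C(C)C)c1CCc1ccc(OS(=O)(=O)c2ccc(C)cc2)cc1 | intermediate
19 | methyl 4-hydroxy-6-[2-(4-hydroxyphenyl)ethyl]-2-methoxy-3,5-bis(3-methylbut-2-en-1-yl)benzoate (not isolated) | COC(=O)c1c(OC)c(CC=C(C)C)c(O)c(CC=C(C)C)c1CCc1ccc(O)cc1 | intermediate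
20 | 4-hydroxy-6-[2-(4-hydroxyphenyl)ethyl]-2-methoxy-3,5-bis(3-methylbut-2-en-1-yl)benzoic acid (achiral) | COc1c(CC=C(C)C)c(O)c(CC=C(C)C)c(CCc2ccc(O)cc2)c1C(=O)O | target

## Summary

Total step count: 12. Longest linear sequence: 12 steps (fully linear, 1 to 20).

**Steps most likely to fail, with fallbacks**

Step 12 (saponification of the di-ortho-substituted ester next to a para-phenoxide; the acid is prone to decarboxylation). The fallback sets out from 18 and comes back at 20, and it makes no compound outside the list (F0). The sulfonate alone is cleaved under milder conditions (KOH, aqueous dioxane, 50 °C) and the detosylated methyl ester 19 is isolated. The ester is then cleaved at the O–CH3 bond rather than at the shielded carbonyl, by SN2 dealkylation with lithium propanethiolate in HMPA (rt to 50 °C), and cold acidification gives 20.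

Step 5 (aromatisation; typical losses are over-bromination and decarboxylation). The fallback sets out from 8 and comes back at 10. Dione 8 is silylated (TMSOTf, Et3N, CH2Cl2, 0 °C) to methyl 2,4-bis(trimethylsilyloxy)-6-{2-[4-(tosyloxy)phenyl]ethyl}cyclohexa-1,3-diene-1-carboxylate F1. This cyclohexadiene is dehydrogenated with DDQ (benzene, rt) to methyl 2,4-bis(trimethylsilyloxy)-6-{2-[4-(tosyloxy)phenyl]ethyl}benzoate F2. Dilute HCl in THF removes the silyl groups and gives 10, with no halogen and no hot acid.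

Step 4 (tandem Michael/Claisen run under non-standard aprotic conditions to protect the sulfonate). The fallback sets out from 3 and 6 and comes back at 8, forming the two C–C bonds separately. Knoevenagel condensation of 3 with 6 (TiCl4, pyridine, THF, 0 °C) gives dimethyl 2-{3-[4-(tosyloxy)phenyl]propylidene}malonate F3. Mukaiyama–Michael addition of 2-(trimethylsilyloxy)propene (TiCl4, CH2Cl2, −78 °C) gives the adduct 7, now isolated. Brief treatment with t-BuOK (1.05 eq, THF, 0 °C to rt) closes it to 8.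

## Further compounds

F0 | step 12 | none | none
F1 | step 5 | methyl 2,4-bis(trimethylsilyloxy)-6-{2-[4-(tosyloxy)phenyl]ethyl}cyclohexa-1,3-diene-1-carboxylate | COC(=O)C1=C(O[Si](C)(C)C)C=C(O[Si](C)(C)C)CC1CCc1ccc(OS(=O)(=O)c2ccc(C)cc2)cc1
F2 | step 5 | methyl 2,4-bis(trimethylsilyloxy)-6-{2-[4-(tosyloxy)phenyl]ethyl}benzoate | COC(=O)c1c(O[Si](C)(C)C)cc(O[Si](C)(C)C)cc1CCc1ccc(OS(=O)(=O)c2ccc(C)cc2)cc1
F3 | step 4 | dimethyl 2-{3-[4-(tosyloxy)phenyl]propylidene}malonate | COC(=O)C(=CCCc1ccc(OS(=O)(=O)c2ccc(C)cc2)cc1)C(=O)OC
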